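Free catalyst that never died cannot give these two runs: gamma, with half the charge of alpha, ran 2.40 times as long (3.00 d against 30.0 h), yet shows 26.4% product against 28.2%.

| flask | substrate | reagent | free catalyst | remark |
|---|---|---|---|---|
| alpha | 1.5 M | 1.3 equiv | 0.1 mol% | the very flask that is asked about, followed so far |
| gamma | 1.5 M | 1.3 equiv | 0.05 mol% | run made earlier |
| flask | 1.5 M | 1.30 equiv | 0.1 mol% |  |

- alpha (time / h: product / %, substrate / %): 3.00: 4.1, 95.9; 5.00: 5.5, 94.1; 8.00: 10.0, 90.3; 12.0: 13.2, 87.8; 20.0: 20.1, 79.2; 30.0: 28.2, 72.8; 40.0: 35.1, 65.8
- gamma (time / d: product / %, substrate / %): 0.333: 4.1, 94.5; 0.500: 6.8, 93.5; 0.833: 11.3, 89.2; 1.25: 15.2, 86.6; 1.67: 18.0, 81.6; 3.00: 26.4, 73.8; 4.00: 30.1, 69.7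

(standard deviation of a reading: 0.5 percentage points)

* factor on the rate of making product when 20% of the substrate are converted if free catalyst is charged twice over
* factor on the rate when 20% of the substrate are converted if free catalyst is charged at 0.5 mol% instead

- steps thought possible: catalyst intermediate C <-> catalyst intermediate D; catalyst intermediate A -> spent catalyst; catalyst intermediate D -> free catalyst + product; catalyst intermediate B <-> by-product + catalyst intermediate C; substrate + catalyst intermediate A <-> catalyst intermediate B; reagent + free catalyst -> catalyst intermediate A

So catalyst is lost with the clock. In the alpha run the second 20.0 h made 0.746 of what the first 20.0 h made, which reads as a loss of 0.0146 h⁻¹. With substrate and reagent frozen at their charge, such a falling pace adds up to 79.2% for alpha: this is the ceiling, the product a charge makes before its catalyst has died, proportional to the charge. The rate is then the loss constant times the room left under the ceiling. As a check, half that ceiling gives 29.9% at 4.00 d for gamma, which read 30.1%.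

The factor on the rate at fixed conversion is the room under the raised ceiling over the room under the old one. That has two extremes. With a ceiling far above the conversion, the factor for a doubled charge is simply 2; with a ceiling just above it, the old room shrinks towards nothing and the factor grows without end. Alpha lies near the first, its ceiling being 3.96 times 20%, so my reckoning for doubling is 2.34.

The forecast gives 2.33 and 6.3, on its reading of “catalyst death that depends on clock time, not turnover”.

    catalyst intermediate C ⇌ catalyst intermediate D (K = 0.573, k = 8540 h⁻¹)
    catalyst intermediate A → spent catalyst (k = 0.0358 h⁻¹)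
    catalyst intermediate D → free catalyst + product (k = 72.1 h⁻¹)
    catalyst intermediate B ⇌ by-product + catalyst intermediate C (K = 7.84 M, k = 1490 h⁻¹)
    substrate + catalyst intermediate A ⇌ catalyst intermediate B (K = 0.770 M⁻¹, k = 24.7 M⁻¹ h⁻¹)
    reagent + free catalyst → catalyst intermediate A (k = 32.6 M⁻¹ h⁻¹)

The flask gives 2.29 and 6.15; the ceiling scaled to 0.5 mol%, a paper 396% of the substrate, gives 6.35 for the second. Catalyst intermediate A goes to spent catalyst with a half-life of 0.807 d, whereas reagent at 6.00 d has a half-life of 29 d by its step with free catalyst, far longer. At 60.0 d the flask holds 100% of its catalyst as spent catalyst, beside 38.2% of its substrate charge and 52.4% of its reagent charge.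

The runs were computed with constants of no real substance; the scatter is artificial.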